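The oxolane ring is numbered O1, C2 (pentyl), C3 (acyloxy), C4 (CH2), C5 (carbinol side chain). The plan rests on cutting it into a C2–C3–C4 unit and the C5=O1 carbonyl of an aldehyde, and on reading the C3 oxygen as a masked silyl group whose β-cation stabilisation links both events. A SnCl4-promoted [3+2] annulation of (R)-3-(dimethylphenylsilyl)oct-1-ene with chelating (R)-2-(benzyloxy)undec-10-enal should join the two halves, close the ring with a 1,2-silyl shift and set C2, C3 and C5 in one operation. Tamao–Fleming oxidation (retention), Mitsunobu esterification with palmitic acid (inversion at C3) and debenzylation complete the route.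

Key step: step 7

Remark: C1′ is the carbinol carbon of the side chain; compounds 1, 4, 5 and 13 and all unnumbered reagents are taken as commercial.

Step 1
Reactants: 1 (E)-oct-2-en-1-ol
Product: 2 diethyl (E)-oct-2-en-1-yl phosphate
Conditions: ClP(O)(OEt)2, pyridine, DMAP (cat.), CH2Cl2, 0 °C → rt
Reagents that add atoms: diethyl chlorophosphate, CCOP(=O)(Cl)OCC
Why: O-phosphorylation of a primary allylic alcohol under amine base should leave the E alkene untouched and provides the leaving group for the allylic substitution.

Step 2
Reactants: 2 diethyl (E)-oct-2-en-1-yl phosphate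
Product: 3 (R)-dimethyl(oct-1-en-3-yl)(phenyl)silane
Conditions: PhMe2Si–Bpin, CuCl (5 mol%), chiral 4,5-diphenylimidazolinium salt (NHC precursor, 6 mol%, enantiomer that gives the R silane), NaOMe, CH2Cl2, 0 °C
Reagents that add atoms: (dimethylphenylsilyl)boronic acid pinacol ester, CC1(C)OB(OC1(C)C)[Si](C)(C)c1ccccc1
Why: Copper-catalysed enantioselective allylic substitution with a silyl nucleophile (Si–B transmetalation to a chiral NHC–Cu–SiMe2Ph species, γ-selective SN2′ displacement of phosphate) is a known route from linear E allylic phosphates to branched α-chiral allylsilanes, and the ligand enantiomer fixes the alkene face that receives silicon and so the R centre.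

Step 3
Reactants: 4 (R)-glycidyl trityl ether; 5 8-bromooct-1-ene
Product: 7 (R)-1-(trityloxy)undec-10-en-2-ol, via oct-7-en-1-ylmagnesium bromide 6 (not isolated)
Conditions: 5, Mg turnings, THF, rt; then 4, CuI (10 mol%), THF, −30 → 0 °C; aq NH4Cl
Reagents that add atoms: none
Why: Copper-catalysed Grignard opening of a terminal epoxide occurs by SN2 at the unsubstituted carbon, so the stereocentre of 4 passes unchanged into the secondary alcohol while the trityl ether is inert.

Step 4
Reactants: 7 (R)-1-(trityloxy)undec-10-en-2-ol
Product: 8 [(R)-2-(benzyloxy)undec-10-en-1-yl] trityl ether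
Conditions: NaH, BnBr, n-Bu4NI (cat.), THF/DMF, 0 °C → rt
Reagents that add atoms: benzyl bromide, BrCc1ccccc1
Why: Williamson etherification of the secondary alkoxide installs the benzyl ether that later serves as the chelating group, and a trityl ether cannot migrate under base.

Step 5
Reactants: 8 [(R)-2-(benzyloxy)undec-10-en-1-yl] trityl ether
Product: 9 (R)-2-(benzyloxy)undec-10-en-1-ol
Conditions: p-TsOH·H2O (cat.), MeOH/CH2Cl2, rt
Reagents that add atoms: none
Why: Acid-catalysed solvolysis of the trityl ether (SN1 transfer of the trityl cation to methanol) should free the primary alcohol, the benzyl ether and the terminal alkene being stable to mild acid.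

Step 6
Reactants: 9 (R)-2-(benzyloxy)undec-10-en-1-ol
Product: 10 (R)-2-(benzyloxy)undec-10-enal
Conditions: Dess–Martin periodinane, CH2Cl2, 0 °C → rt; used at once
Reagents that add atoms: none
Why: Dess–Martin oxidation should give the aldehyde under neutral, non-epimerising conditions, and immediate use protects the α-benzyloxy stereocentre.

Step 7
Reactants: 3 (R)-dimethyl(oct-1-en-3-yl)(phenyl)silane; 10 (R)-2-(benzyloxy)undec-10-enal
Product: 11 {(2S,3R,5R)-5-[(1R)-1-(benzyloxy)dec-9-en-1-yl]-2-pentyloxolan-3-yl}dimethyl(phenyl)silane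
Conditions: 10, SnCl4 (1.05 equiv), 4 Å MS, CH2Cl2, −78 °C; then 3 (1.3 equiv), −78 → −45 °C; aq NaHCO3
Reagents that add atoms: none
Why: Lewis-acid [3+2] annulation of an α-chiral allylsilane with an aldehyde, the closest known reaction type being the allylsilane–aldehyde oxolane annulation with 1,2-silyl shift: the terminal CH2 of 3 adds anti-SE2′ to the SnCl4-chelated carbonyl of 10 (C4–C5 bond), silicon bridges the resulting β-cation and migrates from C2 to C3, and the tin alkoxide attacks C2 anti to silicon (O1–C2 bond). The oxolane closes by this invertive opening of the three-membered siliranium at its far carbon, an endo-mode (5-endo) opening that leaves silicon as a substituent on ring carbon C3. C5 is controlled by the five-membered O–Sn–O chelate of 10, attacked on the face away from the C1′ alkyl chain (Cram chelate model, threo C5/C1′); C2 is controlled by the R silicon-bearing centre of 3, which is inverted; C3 is controlled by the H-inside conformer of 3, which puts silicon on the face opposite the new C–C bond and hence trans to pentyl. The 2,5-trans relationship follows because each partner offers one face only, the R/R pairing being the one that maps onto the target. The step needs annulation to win over desilylative Hosomi–Sakurai allylation, which the slowly cleaved PhMe2Si group, the non-coordinating solvent and the low temperature should secure, and it needs the distal terminal alkene and the benzyl ether to stay inert, as expected at −78 °C.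

Step 8
Reactants: 11 {(2S,3R,5R)-5-[(1R)-1-(benzyloxy)dec-9-en-1-yl]-2-pentyloxolan-3-yl}dimethyl(phenyl)silane
Product: 12 (2S,3R,5R)-5-[(1R)-1-(benzyloxy)dec-9-en-1-yl]-2-pentyloxolan-3-ol
Conditions: t-BuOOH (in excess over KH), KH, NMP, 0 °C → rt; then n-Bu4NF, 70 °C
Reagents that add atoms: tert-butyl hydroperoxide, CC(C)(C)OO
Why: Tamao–Fleming oxidation in its nucleophilic variant (peroxide anion and fluoride attack silicon, phenyl is expelled and C3 migrates from silicon to oxygen with retention) needs no electrophile, so the terminal alkene and the benzyl ether should survive and the hydroxyl emerges trans to pentyl.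

Step 9
Reactants: 12 (2S,3R,5R)-5-[(1R)-1-(benzyloxy)dec-9-en-1-yl]-2-pentyloxolan-3-ol; 13 palmitic acid
Product: 14 (2S,3S,5R)-5-[(1R)-1-(benzyloxy)dec-9-en-1-yl]-2-pentyloxolan-3-yl hexadecanoate
Conditions: PPh3, DIAD, toluene, 0 °C → rt
Reagents that add atoms: none
Why: Mitsunobu esterification activates the C3 hydroxyl as an oxyphosphonium ion that palmitate displaces by SN2 with inversion, which installs the acyl group and turns the 2,3-trans alcohol into the required 2,3-cis (3S) ester in one step.

Step 10
Reactants: 14 (2S,3S,5R)-5-[(1R)-1-(benzyloxy)dec-9-en-1-yl]-2-pentyloxolan-3-yl hexadecanoate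
Product: 15 (2S,3S,5R)-5-[(1R)-1-hydroxydec-9-en-1-yl]-2-pentyloxolan-3-yl hexadecanoate (CNP0186581.1)
Conditions: BCl3, pentamethylbenzene, CH2Cl2, −78 °C; then MeOH/H2O
Reagents that add atoms: none
Why: Lewis-acid debenzylation with BCl3 and pentamethylbenzene as a non-basic cation scavenger cleaves the benzyl ether by ionisation and Friedel–Crafts trapping of the benzyl cation at low temperature, where the ester, the oxolane ring and the terminal alkene are expected to persist and no stereocentre is touched.

Compound list
1 | (E)-oct-2-en-1-ol | CCCCC/C=C/CO | starting material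
2 | diethyl (E)-oct-2-en-1-yl phosphate | CCCCC/C=C/COP(=O)(OCC)OCC | intermediate
3 | (R)-dimethyl(oct-1-en-3-yl)(phenyl)silane | C=C[C@@H](CCCCC)[Si](C)(C)c1ccccc1 | intermediate
4 | (R)-glycidyl trityl ether, (R)-2-[(trityloxy)methyl]oxirane | C(OC[C@H]1CO1)(c1ccccc1)(c1ccccc1)c1ccccc1 | starting material
5 | 8-bromooct-1-ene | C=CCCCCCCBr | starting material
6 | oct-7-en-1-ylmagnesium bromide | C=CCCCCCC[Mg]Br | intermediate (not isolated)
7 | (R)-1-(trityloxy)undec-10-en-2-ol | C=CCCCCCCC[C@@H](O)COC(c1ccccc1)(c1ccccc1)c1ccccc1 | intermediate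
8 | [(R)-2-(benzyloxy)undec-10-en-1-yl] trityl ether | C=CCCCCCCC[C@@H](OCc1ccccc1)COC(c1ccccc1)(c1ccccc1)c1ccccc1 | intermediate
9 | (R)-2-(benzyloxy)undec-10-en-1-ol | C=CCCCCCCC[C@@H](OCc1ccccc1)CO | intermediate
10 | (R)-2-(benzyloxy)undec-10-enal | C=CCCCCCCC[C@@H](OCc1ccccc1)C=O | intermediate
11 | {(2S,3R,5R)-5-[(1R)-1-(benzyloxy)dec-9-en-1-yl]-2-pentyloxolan-3-yl}dimethyl(phenyl)silane | C=CCCCCCCC[C@@H](OCc1ccccc1)[C@H]1C[C@@H]([Si](C)(C)c2ccccc2)[C@H](CCCCC)O1 | intermediate
12 | (2S,3R,5R)-5-[(1R)-1-(benzyloxy)dec-9-en-1-yl]-2-pentyloxolan-3-ol | C=CCCCCCCC[C@@H](OCc1ccccc1)[C@H]1C[C@@H](O)[C@H](CCCCC)O1 | intermediate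
13 | palmitic acid (hexadecanoic acid) | CCCCCCCCCCCCCCCC(=O)O | starting material
14 | (2S,3S,5R)-5-[(1R)-1-(benzyloxy)dec-9-en-1-yl]-2-pentyloxolan-3-yl hexadecanoate | C=CCCCCCCC[C@@H](OCc1ccccc1)[C@H]1C[C@H](OC(=O)CCCCCCCCCCCCCCC)[C@H](CCCCC)O1 | intermediate
15 | (2S,3S,5R)-5-[(1R)-1-hydroxydec-9-en-1-yl]-2-pentyloxolan-3-yl hexadecanoate | C=CCCCCCCC[C@@H](O)[C@H]1C[C@H](OC(=O)CCCCCCCCCCCCCCC)[C@H](CCCCC)O1 | target

Total step count: 10. Longest linear sequence: 8 steps (steps 3 to 10).

Steps most likely to fail

Step 7. What may go wrong: mismatched double stereodifferentiation, in which the synclinal approach preferred by a chelated aldehyde (leading to a 2,5-cis ring) opposes the pairing of faces needed for the 2,5-trans ring, and desilylative allylation in place of silyl migration.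

Step 8. What may go wrong: incomplete activation of the hindered silane, or base- and fluoride-induced β-elimination of the ring oxygen with opening of the oxolane. The fallback sets out from 11 and comes back at 12. It replaces the nucleophilic one-flask oxidation by an electrophilic two-stage sequence through an isolated halosilane. HBF4·OEt2 in CH2Cl2 (0 °C → rt) should remove the phenyl group by ipso-protodesilylation to give fluoro{(2S,3R,5R)-5-[(1R)-1-(benzyloxy)dec-9-en-1-yl]-2-pentyloxolan-3-yl}dimethylsilane F1. Tamao oxidation with H2O2, KF and KHCO3 in THF/MeOH should then deliver 12 with retention. These conditions contain no alkene-reactive electrophile.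

Step 9. What may go wrong: slow SN2 displacement on the face cis to the pentyl group, with elimination of the oxyphosphonium intermediate or recovery of alcohol. The fallback sets out from 12 and comes back at 14. Dess–Martin oxidation should give (2S,5R)-5-[(1R)-1-(benzyloxy)dec-9-en-1-yl]-2-pentyloxolan-3-one F2. LiBH(s-Bu)3 in THF at −78 °C should deliver hydride to the face anti to the C2 pentyl group and give the cis alcohol (2S,3S,5R)-5-[(1R)-1-(benzyloxy)dec-9-en-1-yl]-2-pentyloxolan-3-ol F3. Acylation with palmitoyl chloride (pyridine, DMAP, CH2Cl2) should then give 14.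

Further compounds
F1 | step 8 | fluoro{(2S,3R,5R)-5-[(1R)-1-(benzyloxy)dec-9-en-1-yl]-2-pentyloxolan-3-yl}dimethylsilane | C=CCCCCCCC[C@@H](OCc1ccccc1)[C@H]1C[C@@H]([Si](C)(C)F)[C@H](CCCCC)O1
F2 | step 9 | (2S,5R)-5-[(1R)-1-(benzyloxy)dec-9-en-1-yl]-2-pentyloxolan-3-one | C=CCCCCCCC[C@@H](OCc1ccccc1)[C@H]1CC(=O)[C@H](CCCCC)O1
F3 | step 9 | (2S,3S,5R)-5-[(1R)-1-(benzyloxy)dec-9-en-1-yl]-2-pentyloxolan-3-ol | C=CCCCCCCC[C@@H](OCc1ccccc1)[C@H]1C[C@H](O)[C@H](CCCCC)O1
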